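All constants were chosen freely; the rest is arithmetic.

One decision waited. Before this flask went on, I wanted to know whether it needed its whole time, and whether the next run could take a larger charge of substrate at the same catalyst loading.

substrate 11 mM; free catalyst 2.7 mol%; time 15 d

    substrate + free catalyst ⇌ catalyst intermediate A (K1 = 220 M⁻¹, k1 = 31000 M⁻¹ h⁻¹)
    catalyst intermediate A ⇌ catalyst intermediate B (K2 = 1.1, k2 = 11 h⁻¹)
    catalyst intermediate B → free catalyst + product (k3 = 32 h⁻¹)

* why nothing more happens at 15 d, or that something still does (no working catalyst is left / it is still moving / all of the substrate has reacted / forward and back rates have come level)
* conversion of substrate at 15 d
* amount of product at 15 d, in percent of the substrate charged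

The last step has no back arrow and no step destroys catalyst, so I took the end state to be product and free catalyst, and what remained was the pace. The reverse constants of the first two steps are 141 h⁻¹ and 10.0 h⁻¹. With the catalyst forms in steady state, these give a saturated turnover frequency of 6.64 h⁻¹ and a Michaelis constant of 3.82 mM. As a fraction of the charge, that constant is 0.347, the fraction of substrate left when turnover runs at half its saturated value. A saturated catalyst at this loading would pass the whole charge in 5.58 h.

Integrating the rate law in fractions of the charge, I added 0.900 of that saturated time to 2.3 times the Michaelis fraction times the saturated time. This gave 9.47 h, which I called the clearing time: the time to convert a fraction 0.900 of the charge. The flask's 15 d is 38.0 clearing times, so I committed to complete conversion and to a shorter next run.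

The forecast gave all of the substrate has reacted, with conversion 100% and product 100%, holding that “the charge is gone within about a day”.

The simulation gave all of the substrate has reacted, with conversion 100% and product 100%, as the forecast said. This flask already held >99.9% product at 1.50 d, and a fraction 0.900 of its conversion stood at 9.49 h, against a clearing time of 9.47 h. In the neighbouring flask with 19 mM of substrate at the same loading, the saturated time stays 5.58 h. The Michaelis fraction drops to 0.201, so the clearing time shortens to 7.60 h. That flask, read at 15.0 d, held 100% product, with 0% of its substrate left.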